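**Retrosynthetic overview**
- The target is the C13 acetate of the cyclised product with the ester removed; that acetate comes from a single cascade on an open-chain (3R,6Z,10E)-tetraene acetate: bromiranium at C14=C15, then the C4–C5 bond (ring A), then the C9–C10 bond (ring B), then loss of H7.
- The (10E) olefin gives the trans ring fusion with equatorial bromide. The (6Z) olefin forces the C9 side chain axial, trans to the C10 methyl, which is the configuration the target SMILES demands. C13 comes from (R)-linalool.
- The tetraene is assembled at C8–C9 by alkylating geranyl phenyl sulfone with a (Z)-allylic bromide, then reductive desulfonylation.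
- The (Z)-allylic bromide comes from (R)-linalool: silyl ether, chemoselective ozonolysis, Still–Gennari olefination, reduction, bromination.

Assumption: labdane numbering is used for the bicyclic compounds; catalyst K is 3,3′-bis(2,4,6-triisopropylphenyl)-5,5′,6,6′,7,7′,8,8′-octahydro-1,1′-binaphthalene-2,2′-diyl N-(trifluoromethylsulfonyl)phosphoramidothioate, (ArO)2P(=S)NHSO2CF3, and the enantiomer that delivers Br+ to the face giving C3 = R is the one used.

**Step 1**
Reactants: 1 (R)-(−)-linalool; 2 triethylsilyl trifluoromethanesulfonate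
Product: 3 triethyl{[(3R)-3,7-dimethylocta-1,6-dien-3-yl]oxy}silane
Conditions: TESOTf, 2,6-lutidine, CH2Cl2, −78 → 0 °C
Reagents that add atoms: triethylsilyl trifluoromethanesulfonate (2), CC[Si](CC)(CC)OS(=O)(=O)C(F)(F)F
Why: O-silylation of the hindered tertiary alcohol with a silyl triflate and a hindered base is standard and leaves the chiral-pool C3 centre (later C13) untouched.

**Step 2**
Reactants: 3 triethyl{[(3R)-3,7-dimethylocta-1,6-dien-3-yl]oxy}silane; 4 ozone
Product: 6 (4R)-4-methyl-4-[(triethylsilyl)oxy]hex-5-enal, via ozonide 5 (not isolated)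
Conditions: O3 (1.0 equiv, Sudan Red 7B end point), CH2Cl2, −78 °C; then PPh3, −78 → 23 °C
Reagents that add atoms: ozone (4), [O-][O+]=O
Why: Chemoselective ozonolysis: ozone attacks the electron-rich trisubstituted olefin far faster than the hindered monosubstituted vinyl group, and PPh3 reduces the ozonide to the aldehyde.

**Step 3**
Reactants: 6 (4R)-4-methyl-4-[(triethylsilyl)oxy]hex-5-enal; 7 ethyl 2-[bis(2,2,2-trifluoroethoxy)phosphoryl]propanoate
Product: 8 ethyl (2Z,6R)-2,6-dimethyl-6-[(triethylsilyl)oxy]octa-2,7-dienoate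
Conditions: 7, KN(SiMe3)2, 18-crown-6, THF, −78 °C; then 6
Reagents that add atoms: ethyl 2-[bis(2,2,2-trifluoroethoxy)phosphoryl]propanoate (7), CCOC(=O)C(C)P(=O)(OCC(F)(F)F)OCC(F)(F)F
Why: Still–Gennari olefination gives the kinetic (Z)-2-methyl enoate (typically ≥15:1), fixing the olefin geometry that step 11 translates into the C9 configuration.

**Step 4**
Reactants: 8 ethyl (2Z,6R)-2,6-dimethyl-6-[(triethylsilyl)oxy]octa-2,7-dienoate
Product: 9 (2Z,6R)-2,6-dimethyl-6-[(triethylsilyl)oxy]octa-2,7-dien-1-ol
Conditions: i-Bu2AlH (2.5 equiv), CH2Cl2, −78 °C; Rochelle salt work-up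
Reagents that add atoms: none
Why: 1,2-Reduction of the enoate by i-Bu2AlH gives the allylic alcohol without touching olefin geometry or the silyl ether.

**Step 5**
Reactants: 9 (2Z,6R)-2,6-dimethyl-6-[(triethylsilyl)oxy]octa-2,7-dien-1-ol; 10 tetrabromomethane
Product: 11 {[(3R,6Z)-8-bromo-3,7-dimethylocta-1,6-dien-3-yl]oxy}triethylsilane
Conditions: CBr4, PPh3, 2,6-lutidine, CH2Cl2, −20 → 0 °C
Reagents that add atoms: tetrabromomethane (10), BrC(Br)(Br)Br
Why: The Appel reaction converts the primary allylic alcohol into the bromide under neutral conditions with retention of the (Z) geometry.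

**Step 6**
Reactants: 12 geranyl bromide; 13 sodium benzenesulfinate
Product: 14 geranyl phenyl sulfone, {[(2E)-3,7-dimethylocta-2,6-dien-1-yl]sulfonyl}benzene
Conditions: PhSO2Na, DMF, 23 °C
Reagents that add atoms: sodium benzenesulfinate (13), [Na+].[O-]S(=O)c1ccccc1
Why: SN2 S-alkylation of the sulfinate by the primary allylic bromide gives the sulfone with the (E) olefin unchanged.

**Step 7**
Reactants: 14 geranyl phenyl sulfone; 11 {[(3R,6Z)-8-bromo-3,7-dimethylocta-1,6-dien-3-yl]oxy}triethylsilane
Product: 16 triethyl{[(3R,6Z,10E)-3,7,11,15-tetramethyl-9-(phenylsulfonyl)hexadeca-1,6,10,14-tetraen-3-yl]oxy}silane (both C9 epimers), via lithiated sulfone 15 (not isolated)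
Conditions: n-BuLi, THF–DMPU, −78 °C; then 11, −78 → −20 °C
Reagents that add atoms: none
Why: Alkylation of the α-sulfonyl carbanion by SN2 at the primary allylic bromide forms the C8–C9 bond head-to-tail without allylic transposition; the sulfone-bearing centre is removed in the next step.

**Step 8**
Reactants: 16 triethyl{[(3R,6Z,10E)-3,7,11,15-tetramethyl-9-(phenylsulfonyl)hexadeca-1,6,10,14-tetraen-3-yl]oxy}silane
Product: 17 triethyl{[(3R,6Z,10E)-3,7,11,15-tetramethylhexadeca-1,6,10,14-tetraen-3-yl]oxy}silane
Conditions: PdCl2(dppp) (5 mol %; dppp = 1,3-bis(diphenylphosphino)propane), LiBHEt3, THF, 0 °C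
Reagents that add atoms: none
Why: Palladium-catalysed reductive desulfonylation proceeds through a π-allylpalladium intermediate that takes hydride at its less substituted terminus (C9), so the (10E) trisubstituted olefin keeps its position and geometry.

**Step 9**
Reactants: 17 triethyl{[(3R,6Z,10E)-3,7,11,15-tetramethylhexadeca-1,6,10,14-tetraen-3-yl]oxy}silane
Product: 18 (3R,6Z,10E)-3,7,11,15-tetramethylhexadeca-1,6,10,14-tetraen-3-ol
Conditions: HF·pyridine, pyridine, THF, 0 → 23 °C
Reagents that add atoms: none
Why: Fluoride-driven Si–O cleavage under pyridine buffering leaves the acid-sensitive polyene and the tertiary allylic alcohol intact.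

**Step 10**
Reactants: 18 (3R,6Z,10E)-3,7,11,15-tetramethylhexadeca-1,6,10,14-tetraen-3-ol; 19 acetic anhydride
Product: 20 (3R,6Z,10E)-3,7,11,15-tetramethylhexadeca-1,6,10,14-tetraen-3-yl acetate
Conditions: Ac2O, DMAP, Et3N, CH2Cl2, 35 °C
Reagents that add atoms: acetic anhydride (19), CC(=O)OC(C)=O
Why: DMAP-catalysed acylation caps the tertiary alcohol as an acetate, whose alkyl oxygen cannot trap the C8 cation in step 11 (a free OH or silyl ether would close the 8,13-ether).

**Step 11**
Reactants: 20 (3R,6Z,10E)-3,7,11,15-tetramethylhexadeca-1,6,10,14-tetraen-3-yl acetate; 21 N-bromosuccinimide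
Product: 24 (3R,5S,9S,10S,13R)-3-bromolabda-7,14-dien-13-yl acetate, via bromiranium ion 22 (not isolated), via C8 cation 23 (not isolated)
Conditions: NBS (1.05 equiv), catalyst K (10 mol %), 4 Å MS, toluene–CH2Cl2 4:1 (5 mM), −78 °C, dark
Reagents that add atoms: N-bromosuccinimide (21), O=C1CCC(=O)N1Br
Why: Proposed new method: catalytic enantioselective bromonium-induced bicyclisation of an alkene-terminated polyene through a (Z)-olefin relay — NBS, almost insoluble in the cold medium so that background bromination is negligible, brominates the thiophosphoryl sulfur of K to a neutral chiral S–Br donor that hands Br+ to the least hindered, most electron-rich C14=C15 olefin inside the 3,3′-aryl pocket (face selection sets C3 = R in 22, which stays ion-paired with the chiral thiophosphoramidate so olefin-to-olefin Br+ scrambling is suppressed); anti opening of 22 by the (10E) olefin through a chair sets C5 and C10 (trans-decalin, equatorial Br cis to the C10 methyl); the (6Z) olefin then closes ring B through a chair that forces C11 axial and trans to the C10 methyl (C9 = S), giving 23; in 23 the C9–H is equatorial and orthogonal to the empty p orbital, so the catalyst anion removes the aligned axial C7–H and leaves the Δ7 olefin, while the acetate and the deactivated vinyl group cannot trap the cation; the closest known reaction types are chiral Lewis-base-promoted bromo- and iodocyclisations of arene- or phenol-terminated geranyl and homogeranyl substrates and stoichiometric achiral bromonium polyene cyclisations, neither shown with alkene termination or a (Z) relay.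

**Step 12**
Reactants: 24 (3R,5S,9S,10S,13R)-3-bromolabda-7,14-dien-13-yl acetate
Product: 25 (3R,5S,9S,10S,13R)-3-bromolabda-7,14-dien-13-ol, i.e. (3R)-5-[(1S,4aS,6R,8aS)-6-bromo-2,5,5,8a-tetramethyl-1,4,4a,5,6,7,8,8a-octahydronaphthalen-1-yl]-3-methylpent-1-en-3-ol (CNP0210577.1)
Conditions: i-Bu2AlH (3 equiv), CH2Cl2, −78 °C; Rochelle salt work-up
Reagents that add atoms: none
Why: Reductive ester cleavage at −78 °C frees the tertiary alcohol; the equatorial neopentyl-type secondary bromide and the trisubstituted olefin are inert and no stereocentre is touched.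

**Compound list**
1 | (R)-(−)-linalool, (3R)-3,7-dimethylocta-1,6-dien-3-ol | C=C[C@](C)(O)CCC=C(C)C | starting material
2 | triethylsilyl trifluoromethanesulfonate | CC[Si](CC)(CC)OS(=O)(=O)C(F)(F)F | starting material
3 | triethyl{[(3R)-3,7-dimethylocta-1,6-dien-3-yl]oxy}silane | C=C[C@](C)(O[Si](CC)(CC)CC)CCC=C(C)C | intermediate
4 | ozone | [O-][O+]=O | starting material
5 | ozonide, 3,3-dimethyl-5-{(3R)-3-methyl-3-[(triethylsilyl)oxy]pent-4-en-1-yl}-1,2,4-trioxolane (both epimers at the ring CH) | C=C[C@](C)(O[Si](CC)(CC)CC)CCC1OOC(C)(C)O1 | intermediate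
6 | (4R)-4-methyl-4-[(triethylsilyl)oxy]hex-5-enal | C=C[C@](C)(O[Si](CC)(CC)CC)CCC=O | intermediate
7 | ethyl 2-[bis(2,2,2-trifluoroethoxy)phosphoryl]propanoate | CCOC(=O)C(C)P(=O)(OCC(F)(F)F)OCC(F)(F)F | starting material
8 | ethyl (2Z,6R)-2,6-dimethyl-6-[(triethylsilyl)oxy]octa-2,7-dienoate | C=C[C@](C)(O[Si](CC)(CC)CC)CC/C=C(C)\C(=O)OCC | intermediate
9 | (2Z,6R)-2,6-dimethyl-6-[(triethylsilyl)oxy]octa-2,7-dien-1-ol | C=C[C@](C)(O[Si](CC)(CC)CC)CC/C=C(C)\CO | intermediate
10 | tetrabromomethane | BrC(Br)(Br)Br | starting material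
11 | {[(3R,6Z)-8-bromo-3,7-dimethylocta-1,6-dien-3-yl]oxy}triethylsilane | C=C[C@](C)(O[Si](CC)(CC)CC)CC/C=C(C)\CBr | intermediate
12 | geranyl bromide, (2E)-1-bromo-3,7-dimethylocta-2,6-diene | CC(C)=CCC/C(C)=C/CBr | starting material
13 | sodium benzenesulfinate | [Na+].[O-]S(=O)c1ccccc1 | starting material
14 | geranyl phenyl sulfone, {[(2E)-3,7-dimethylocta-2,6-dien-1-yl]sulfonyl}benzene | CC(C)=CCC/C(C)=C/CS(=O)(=O)c1ccccc1 | intermediate
15 | lithiated sulfone, lithium (2E)-3,7-dimethyl-1-(phenylsulfonyl)octa-2,6-dien-1-ide | CC(C)=CCC/C(C)=C/[CH-]S(=O)(=O)c1ccccc1.[Li+] | intermediate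
16 | triethyl{[(3R,6Z,10E)-3,7,11,15-tetramethyl-9-(phenylsulfonyl)hexadeca-1,6,10,14-tetraen-3-yl]oxy}silane (both C9 epimers) | C=C[C@](C)(O[Si](CC)(CC)CC)CC/C=C(C)\CC(S(=O)(=O)c1ccccc1)/C=C(C)/CCC=C(C)C | intermediate
17 | triethyl{[(3R,6Z,10E)-3,7,11,15-tetramethylhexadeca-1,6,10,14-tetraen-3-yl]oxy}silane | C=C[C@](C)(O[Si](CC)(CC)CC)CC/C=C(C)\CC/C=C(C)/CCC=C(C)C | intermediate
18 | (3R,6Z,10E)-3,7,11,15-tetramethylhexadeca-1,6,10,14-tetraen-3-ol | C=C[C@](C)(O)CC/C=C(C)\CC/C=C(C)/CCC=C(C)C | intermediate
19 | acetic anhydride | CC(=O)OC(C)=O | starting material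
20 | (3R,6Z,10E)-3,7,11,15-tetramethylhexadeca-1,6,10,14-tetraen-3-yl acetate | C=C[C@](C)(OC(C)=O)CC/C=C(C)\CC/C=C(C)/CCC=C(C)C | intermediate
21 | N-bromosuccinimide | O=C1CCC(=O)N1Br | starting material
22 | (14R)-14,15-bromiranium ion of 20 | C=C[C@](C)(OC(C)=O)CC/C=C(C)\CC/C=C(C)/CC[C@H]1[Br+]C1(C)C | intermediate
23 | C8 cation, (3R,5S,9S,10S,13R)-13-acetoxy-3-bromolabd-14-en-8-ylium | C=C[C@](C)(OC(C)=O)CC[C@H]1[C+](C)CC[C@@H]2C(C)(C)[C@H](Br)CC[C@]21C | intermediate
24 | (3R,5S,9S,10S,13R)-3-bromolabda-7,14-dien-13-yl acetate (trans-decalin; Br equatorial, cis to the C10 methyl; C9 side chain axial, trans to the C10 methyl) | C=C[C@](C)(OC(C)=O)CC[C@H]1C(C)=CC[C@@H]2C(C)(C)[C@H](Br)CC[C@]21C | intermediate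
25 | (3R,5S,9S,10S,13R)-3-bromolabda-7,14-dien-13-ol, (3R)-5-[(1S,4aS,6R,8aS)-6-bromo-2,5,5,8a-tetramethyl-1,4,4a,5,6,7,8,8a-octahydronaphthalen-1-yl]-3-methylpent-1-en-3-ol | C=C[C@](C)(O)CC[C@H]1C(C)=CC[C@@H]2C(C)(C)[C@H](Br)CC[C@]21C | target

**Totals**
Total steps: 12. Longest linear sequence: 11 (steps 1–5 and 7–12 from 1; step 6 is the side branch).

**Steps most likely to fail**

1. Step 11 (the proposed new step). The risks are insufficient face selectivity, bromination of an internal olefin, arrest after ring A, and the exocyclic Δ8(17) isomer from loss of a methyl proton. The fallback uses known chemistry, sets out from 20 and comes back at 24. Compound 20 is treated with stoichiometric Et2SBr·SbCl5Br in MeNO2 at −25 °C, an achiral bromonium-induced polyene cyclisation. Because C13 is fixed, the two antipodal ring systems are diastereomers: 24 and (3S,5R,9R,10R,13R)-3-bromolabda-7,14-dien-13-yl acetate F1, formed about 1:1. They are separated by preparative HPLC on AgNO3-impregnated silica, which also removes olefin isomers, and 24 goes on to step 12.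

2. Step 8. The risks are hydride delivery to the wrong allyl terminus or partial E/Z scrambling in the π-allyl intermediate. The fallback sets out from 11 and comes back at 17, by-passing 16. Geranyl chloride is converted with active barium (BaI2 reduced by lithium biphenylide, THF, −78 °C) into geranylbarium chloride F2. This couples with 11 at the α-carbon of both allyl partners with retention of both olefin geometries (allylbarium α,α′-cross-coupling), giving 17 directly with no sulfone to remove.

3. Step 2. The risk is over-ozonolysis of the vinyl group or incomplete conversion. The fallback sets out from 3 and comes back at 6. mCPBA (1.0 equiv, NaHCO3, CH2Cl2, 0 °C) epoxidises only the trisubstituted olefin to triethyl{[(3R)-5-(3,3-dimethyloxiran-2-yl)-3-methylpent-1-en-3-yl]oxy}silane F3 (both epoxide epimers). H5IO6 (THF–Et2O, 0 °C) then cleaves the epoxide to aldehyde 6.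

**Further compounds**
F1 | step 11 | (3S,5R,9R,10R,13R)-3-bromolabda-7,14-dien-13-yl acetate | C=C[C@](C)(OC(C)=O)CC[C@@H]1C(C)=CC[C@H]2C(C)(C)[C@@H](Br)CC[C@@]21C
F2 | step 8 | geranylbarium chloride | CC(C)=CCC/C(C)=C/C[Ba]Cl
F3 | step 2 | triethyl{[(3R)-5-(3,3-dimethyloxiran-2-yl)-3-methylpent-1-en-3-yl]oxy}silane (both epoxide epimers) | C=C[C@](C)(O[Si](CC)(CC)CC)CCC1OC1(C)C
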